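**Retrosynthetic overview**

- The biaryl C–C bond is made last, with no halide or boron handle: C1 of 4-methoxy-7-methylnaphthalene-2,5-diol adds to C3 of plumbagin methyl ether under acid catalysis, and the adduct is re-oxidised in the same flask.
- The naphthalenediol is an isomer of 4-methoxy-5,7-dimethylcoumarin. A base-induced lactone-to-carbocycle transposition builds naphthalene ring B, passing through a dearomatised o-quinodimethane trienolate and leaving the methoxy group peri to the free hydroxyl.
- The coumarin comes from C2v-symmetric 3,5-dimethylphenol and malonic acid. This annulation breaks the symmetry: one methyl becomes the future biaryl carbon C1 and the other stays as the 7-methyl group.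
- Ring order: temporary pyranone ring, then naphthalene ring B, then the biaryl bond. The quinone half is bought as plumbagin and O-methylated.

Assumption: the target SMILES carries no stereodescriptor (no stereocentre, biaryl axis unassigned), so the compound is made as drawn, without control of the axis (racemic if the atropisomers do not interconvert).

**Route**

Step 1
Reactants: 1 3,5-dimethylphenol; 2 malonic acid
Product: 3 4-hydroxy-5,7-dimethyl-2H-chromen-2-one
Conditions: ZnCl2 (3 equiv), POCl3 (3 equiv), neat, 65 °C, 30 h; ice water, then Na2CO3 extraction and acidification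
Reagents that add atoms: none
Why: Shah-type 4-hydroxycoumarin synthesis (ortho Friedel–Crafts C-acylation, then lactonisation); the two ortho positions of 1 are equivalent, so one isomer forms and the two methyl groups become different (5-methyl peri to C4, 7-methyl remote).

Step 2
Reactants: 3 4-hydroxy-5,7-dimethyl-2H-chromen-2-one
Product: 4 4-methoxy-5,7-dimethyl-2H-chromen-2-one
Conditions: Me2SO4 (1.2 equiv), K2CO3 (1.5 equiv), acetone, reflux
Reagents that add atoms: dimethyl sulfate, COS(=O)(=O)OC
Why: Williamson-type O-alkylation of the vinylogous carboxylate with a hard methylating agent gives the 4-methoxycoumarin, fixing the methyl ether on the carbon that becomes naphthalene C4.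

Step 3
Reactants: 4 4-methoxy-5,7-dimethyl-2H-chromen-2-one
Product: 6 4-methoxy-7-methylnaphthalene-2,5-diol, via ring-opened methoxyacrylate ester 5 (not isolated)
Conditions: NaOMe (1.1 equiv), MeOH/THF, 25 °C; evaporate; LiN(i-Pr)2 (2.5 equiv), THF, −78 → 0 °C, Ar; then degassed 1 M HCl
Reagents that add atoms: none
Why: Proposed new method: methoxide opens the lactone (strained by the 5-Me/4-OMe peri clash) to phenoxide ester 5 with the aryl group cis to CO2Me; LiN(i-Pr)2 then deprotonates the ortho methyl to a dearomatised o-quinodimethane trienolate whose CH2 terminus closes on the ester carbon (6-exo Claisen, equivalent to a 6π closure), and loss of methoxide plus enolisation gives the naphthalene irreversibly, so the reversible side equilibria (para-methyl anion, alkene isomer, re-lactonisation) drain to 6; the closest known reaction types are lateral-lithiation/Dieckmann cyclisations of o-toluates and the remote lateral metalation–cyclisation of 2′-methylbiaryl-2-carboxamides to 9-phenanthrols; no stereocentre is formed.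

Step 4
Reactants: 7 plumbagin (5-hydroxy-2-methylnaphthalene-1,4-dione)
Product: 8 5-methoxy-2-methylnaphthalene-1,4-dione
Conditions: MeI (5 equiv), Ag2O (1.5 equiv), CH2Cl2, 25 °C, dark
Reagents that add atoms: iodomethane, CI
Why: Purdie methylation (Ag2O/MeI) etherifies the chelated peri hydroxyl under neutral conditions that the base-sensitive methylquinone tolerates.

Step 5
Reactants: 6 4-methoxy-7-methylnaphthalene-2,5-diol; 8 5-methoxy-2-methylnaphthalene-1,4-dione
Product: 10 3-(2,5-dihydroxy-4-methoxy-7-methylnaphthalen-1-yl)-5-methoxy-2-methylnaphthalene-1,4-dione, via biaryl hydroquinone 9 (not isolated)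
Conditions: 8 (2.2 equiv), (PhO)2P(O)OH (10 mol %), CH2Cl2/(CF3)2CHOH 4:1, 0 → 25 °C, Ar
Reagents that add atoms: none
Why: Brønsted-acid-catalysed Michael/Friedel–Crafts arylation of a quinone by a 2-naphthol: C1 of 6 (ortho to OH, para to OMe) adds to C3 of 8 (the only free quinone carbon), the adduct tautomerises to hydroquinone 9, and the second equivalent of 8 oxidises it by quinone–hydroquinone exchange; the 2-methyl group blocks furan closure, and no stereocentre is formed (axis uncontrolled).

**Compound list**

1 | 3,5-dimethylphenol | Cc1cc(C)cc(O)c1 | starting material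
2 | malonic acid | OC(=O)CC(=O)O | starting material
3 | 4-hydroxy-5,7-dimethyl-2H-chromen-2-one | OC1=CC(=O)Oc2cc(C)cc(C)c12 | intermediate
4 | 4-methoxy-5,7-dimethyl-2H-chromen-2-one | COC1=CC(=O)Oc2cc(C)cc(C)c12 | intermediate
5 | methyl (E)-3-(2-hydroxy-4,6-dimethylphenyl)-3-methoxyprop-2-enoate (aryl cis to the ester; present as its sodium phenoxide) | COC(=O)/C=C(OC)\c1c(C)cc(C)cc1O | intermediate (not isolated)
6 | 4-methoxy-7-methylnaphthalene-2,5-diol | COc1cc(O)cc2cc(C)cc(O)c12 | intermediate
7 | plumbagin (5-hydroxy-2-methylnaphthalene-1,4-dione) | CC1=CC(=O)c2c(O)cccc2C1=O | starting material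
8 | 5-methoxy-2-methylnaphthalene-1,4-dione | CC1=CC(=O)c2c(OC)cccc2C1=O | intermediate
9 | 3-(2,5-dihydroxy-4-methoxy-7-methylnaphthalen-1-yl)-5-methoxy-2-methylnaphthalene-1,4-diol | COc1cccc2c(O)c(C)c(-c3c(O)cc(OC)c4c(O)cc(C)cc34)c(O)c12 | intermediate (not isolated)
10 | 3-(2,5-dihydroxy-4-methoxy-7-methylnaphthalen-1-yl)-5-methoxy-2-methylnaphthalene-1,4-dione | COc1cccc2c1C(=O)C(c1c(O)cc(OC)c3c(O)cc(C)cc13)=C(C)C2=O | target

**Step count and risks**

Total steps: 5. Longest linear sequence: 4 steps (1 → 3 → 4 → 6 → 10).

The three steps most likely to fail: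

Step 3 (lactone-to-naphthalene transposition, unprecedented as a one-flask process). The fallback sets out from 4 and comes back at 6. Open 4 with NaOMe in MeOH as before, evaporate, and silylate the phenoxide (t-BuMe2SiCl, imidazole, DMF) to isolate methyl (E)-3-[2-(tert-butyldimethylsilyloxy)-4,6-dimethylphenyl]-3-methoxyprop-2-enoate F1. The neutral silyl ether cannot re-lactonise and its ortho methyl is more acidic than in the phenoxide, so LiN(i-Pr)2 (2.2 equiv, THF, −78 °C) effects an ordinary lateral-lithiation/Claisen closure to 5-(tert-butyldimethylsilyloxy)-4-methoxy-7-methylnaphthalen-2-ol F2. Bu4NF/AcOH in THF then frees 6.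

Step 5 (direct naphthol–quinone union; risks are low electrophilicity of the methylquinone, over-arylation and incomplete re-oxidation). The fallback sets out from 8 and comes back at 10. Brominate 8 (Br2, NaOAc, AcOH, 25 °C; addition, then loss of HBr) to 3-bromo-5-methoxy-2-methylnaphthalene-1,4-dione F3. Naphthol 6 then displaces bromide by conjugate addition–elimination (K2CO3, MeCN, 0 °C, Ar), a redox-neutral union that needs neither oxidant nor excess quinone and gives 10 directly.

Step 2 (O4-methylation may be eroded by 2-methoxychromone formation or C3-methylation next to the peri methyl). The fallback sets out from 3 and comes back at 4. POCl3 (BnEt3NCl, 90 °C) converts 3 into 4-chloro-5,7-dimethyl-2H-chromen-2-one F4. NaOMe (1.05 equiv) in MeOH at 0 °C replaces the chloride at C4 by addition–elimination, which can only give the 4-methoxy isomer 4.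

**Further compounds**

F1 | step 3 | methyl (E)-3-[2-(tert-butyldimethylsilyloxy)-4,6-dimethylphenyl]-3-methoxyprop-2-enoate | COC(=O)/C=C(OC)\c1c(C)cc(C)cc1O[Si](C)(C)C(C)(C)C
F2 | step 3 | 5-(tert-butyldimethylsilyloxy)-4-methoxy-7-methylnaphthalen-2-ol | COc1cc(O)cc2cc(C)cc(O[Si](C)(C)C(C)(C)C)c12
F3 | step 5 | 3-bromo-5-methoxy-2-methylnaphthalene-1,4-dione | CC1=C(Br)C(=O)c2c(OC)cccc2C1=O
F4 | step 2 | 4-chloro-5,7-dimethyl-2H-chromen-2-one | ClC1=CC(=O)Oc2cc(C)cc(C)c12
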